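**Strategy.** Everything rests on disconnecting the bond between the pyran oxygen O1 and carbon C8a of ring A, which traces the chromene half back to encecalin. Ring B is joined later through the enol ether oxygen. The feature exploited is the substitution of ring A: C8a lies para to the C6 acetyl carbon and C4a para to the C7 methoxy group. An acetyl-activated bromide at C8a and an alkenyl chain at C4a therefore fix the linear 6,7-pattern. One palladium-catalysed intramolecular aryl etherification then closes the 2,2-dimethylpyran. Its precursor is 4-bromo-2-methoxyacetophenone bearing a (Z)-3-hydroxy-3-methylbut-1-enyl chain at C5, with ketone and tertiary alcohol unprotected.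

Key step: step 4

Remark on the chemistry: read from the SMILES, the benzylic stereocentre is (S) and the enol ether is (Z), with the ether oxygen and CH2OH on the same side of the double bond. Chromene numbering is used for ring A and the pyran; ring B is the cresol ring.
Remark on the chemistry: carbinol 9 and all later compounds hold a benzylic C–O bond flanked by ortho and para oxygen donors, so every operation from step 5 on is kept neutral or basic.

**Step 1**
Reactants: 1 1-(4-bromo-2-methoxyphenyl)ethanone; 2 N-iodosuccinimide
Product: 3 1-(4-bromo-5-iodo-2-methoxyphenyl)ethanone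
Conditions: NIS (1.1 equiv), CF3CO2H, MeCN, 25 → 50 °C, dark
Reagents that add atoms: N-iodosuccinimide (2), O=C1CCC(=O)N1I
Why: Electrophilic aromatic iodination, in which the methoxy group directs para to C5 (also meta to acetyl and ortho to bromine) while the other activated site C3 is wedged between OMe and Br, so one iodide should form.

**Step 2**
Reactants: 3 1-(4-bromo-5-iodo-2-methoxyphenyl)ethanone; 4 2-methylbut-3-yn-2-ol
Product: 5 1-[4-bromo-5-(3-hydroxy-3-methylbut-1-ynyl)-2-methoxyphenyl]ethanone
Conditions: PdCl2(PPh3)2 (2 mol %), CuI (4 mol %), Et3N, THF, 25 °C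
Reagents that add atoms: none
Why: Sonogashira coupling, in which oxidative addition to C–I is far faster than to C–Br at room temperature, so the alkyne goes only to the future C4a and the bromide is kept for step 4.

**Step 3**
Reactants: 5 1-[4-bromo-5-(3-hydroxy-3-methylbut-1-ynyl)-2-methoxyphenyl]ethanone
Product: 6 (Z)-1-[4-bromo-5-(3-hydroxy-3-methylbut-1-enyl)-2-methoxyphenyl]ethanone
Conditions: H2 (1 atm), Pd/CaCO3 poisoned with Pb(OAc)2, quinoline, EtOAc, 25 °C, stopped after one equivalent of H2
Reagents that add atoms: none
Why: Lindlar-type semihydrogenation, in which syn delivery of hydrogen on the poisoned surface gives the Z alkene and should leave the aryl bromide and the ketone untouched.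

**Step 4**
Reactants: 6 (Z)-1-[4-bromo-5-(3-hydroxy-3-methylbut-1-enyl)-2-methoxyphenyl]ethanone
Product: 7 encecalin (6-acetyl-7-methoxy-2,2-dimethyl-2H-chromene)
Conditions: Pd(OAc)2 (4 mol %), 2-(di-tert-butylphosphino)-1,1'-binaphthyl (5 mol %), Cs2CO3 (1.5 equiv), toluene (0.05 M), 80 °C, Ar
Reagents that add atoms: none
Why: Zerovalent palladium formed from Pd(OAc)2 and the bulky binaphthyl phosphine adds oxidatively to the C8a–Br bond, the only carbon–halogen bond left and one made electron-poor by the acetyl group para to it. Carbonate-assisted exchange of bromide for the tertiary alkoxide gives a seven-membered oxapalladacycle, and C–O reductive elimination contracts it to the six-membered pyran (an exo-type closure, since the replaced C–Br bond lies outside the new ring); this is the Buchwald–Hartwig-type intramolecular aryl etherification established for tertiary alcohols. No stereocentre is created. The Z geometry of the C3=C4 alkene from step 3 keeps oxygen and palladium within bonding distance, so ring closure should outrun intermolecular events. The selectivity needed is etherification over ketone α-arylation, aldol chemistry and hydrodebromination, and it is secured by a weak, poorly soluble base, by dilution, and by an alkoxide with no hydrogen on its carbinol carbon, which shuts the β-hydride path. Regiochemistry needs no control, because bromine already sits at C8a and the alkenyl chain at C4a.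

**Step 5**
Reactants: 7 encecalin
Product: 9 (S)-1-(7-methoxy-2,2-dimethyl-2H-chromen-6-yl)ethanol, via alkoxy-benzodioxaborole 8 (not isolated)
Conditions: (R)-2-methyl-CBS-oxazaborolidine (15 mol %), catecholborane (1.5 equiv), toluene, −78 → −20 °C; MeOH quench, 1 M NaOH wash; Et3N-deactivated silica
Reagents that add atoms: catecholborane, B1Oc2ccccc2O1 (boron and catecholate stay only in 8; 9 keeps hydrogen alone)
Why: Corey–Bakshi–Shibata reduction, in which the ketone binds the catalyst boron with the large aryl group turned away, so hydride reaches the Re face and sets the (S) centre, while catecholborane does not hydroborate the chromene alkene at this temperature.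

**Step 6**
Reactants: 10 2-bromo-5-methylphenol
Product: 11 (2-bromo-5-methylphenoxy)triisopropylsilane
Conditions: iPr3SiCl (1.1 equiv), imidazole (2 equiv), DMF, 25 °C
Reagents that add atoms: chlorotriisopropylsilane, CC(C)[Si](Cl)(C(C)C)C(C)C
Why: Imidazole-promoted O-silylation, giving a bulky aryl silyl ether that tolerates Grignard formation, resists O-to-C silyl migration and the carbonate base of step 9, and still leaves with fluoride.

**Step 7**
Reactants: 11 (2-bromo-5-methylphenoxy)triisopropylsilane; 12 prop-2-yn-1-ol
Product: 15 (Z)-3-iodo-2-[4-methyl-2-(triisopropylsilyloxy)phenyl]prop-2-en-1-ol, via aryl Grignard reagent 13 (not isolated), via oxamagnesole chelate 14 (not isolated)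
Conditions: (a) Mg turnings, THF, 25–45 °C; (b) 12 (0.4 equiv relative to 11), CuI (10 mol %), THF, −10 → 25 °C; (c) I2, THF, −20 → 0 °C; aq Na2S2O3/NH4Cl
Reagents that add atoms: iodine, II; magnesium, [Mg] (kept only in 13 and 14)
Why: Copper-catalysed carbomagnesiation of a propargylic alkoxide, in which one equivalent of 13 deprotonates 12 and a second places its aryl group on C2 while magnesium ends on C3 tied to the alkoxide in the five-membered chelate 14 (net anti addition), so iodinolysis with retention puts iodine cis to CH2OH, the Z geometry required.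

**Step 8**
Reactants: 15 (Z)-3-iodo-2-[4-methyl-2-(triisopropylsilyloxy)phenyl]prop-2-en-1-ol
Product: 16 (Z)-tert-butyl{3-iodo-2-[4-methyl-2-(triisopropylsilyloxy)phenyl]prop-2-enyloxy}dimethylsilane
Conditions: tBuMe2SiCl (1.2 equiv), imidazole (2.5 equiv), CH2Cl2, 0 → 25 °C
Reagents that add atoms: tert-butylchlorodimethylsilane, CC(C)(C)[Si](C)(C)Cl
Why: Standard silyl ether formation, which masks the primary allylic alcohol so that it cannot compete as nucleophile in step 9.

**Step 9**
Reactants: 9 (S)-1-(7-methoxy-2,2-dimethyl-2H-chromen-6-yl)ethanol; 16 (Z)-vinyl iodide (1.2 equiv)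
Product: 17 bis-silyl ether of the target, (S) at the benzylic carbon and (Z) at the enol ether
Conditions: CuI (10 mol %), 3,4,7,8-tetramethyl-1,10-phenanthroline (20 mol %), Cs2CO3 (1.5 equiv), toluene, 80 °C, Ar
Reagents that add atoms: none
Why: Ullmann-type copper-catalysed C–O coupling of a vinyl iodide with an alcohol, which keeps the alkene geometry and never breaks the carbinol C–O bond, so (Z) and (S) are both carried over.

**Step 10**
Reactants: 17 bis-silyl ether
Product: 18 2-[(Z)-3-hydroxy-1-{(1S)-1-(7-methoxy-2,2-dimethyl-2H-chromen-6-yl)ethoxy}prop-1-en-2-yl]-5-methylphenol (target)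
Conditions: Bu4NF (2.5 equiv), THF, 0 °C; pH 7 phosphate buffer; Et3N-deactivated silica
Reagents that add atoms: none
Why: Fluoride-induced desilylation, which removes both silyl groups in one basic operation that should leave the acid-labile enol ether, the benzylic ether and the chromene alone.

**Compound list**
1 | 1-(4-bromo-2-methoxyphenyl)ethanone | COc1cc(Br)ccc1C(C)=O | starting material
2 | N-iodosuccinimide | O=C1CCC(=O)N1I | starting material
3 | 1-(4-bromo-5-iodo-2-methoxyphenyl)ethanone | COc1cc(Br)c(I)cc1C(C)=O | intermediate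
4 | 2-methylbut-3-yn-2-ol | CC(C)(O)C#C | starting material
5 | 1-[4-bromo-5-(3-hydroxy-3-methylbut-1-ynyl)-2-methoxyphenyl]ethanone | COc1cc(Br)c(C#CC(C)(C)O)cc1C(C)=O | intermediate
6 | (Z)-1-[4-bromo-5-(3-hydroxy-3-methylbut-1-enyl)-2-methoxyphenyl]ethanone | COc1cc(Br)c(/C=C\C(C)(C)O)cc1C(C)=O | intermediate
7 | encecalin, 6-acetyl-7-methoxy-2,2-dimethyl-2H-chromene | COc1cc2OC(C)(C)C=Cc2cc1C(C)=O | intermediate
8 | (S)-2-[1-(7-methoxy-2,2-dimethyl-2H-chromen-6-yl)ethoxy]-1,3,2-benzodioxaborole | COc1cc2c(cc1[C@H](C)OB1Oc3ccccc3O1)C=CC(C)(C)O2 | intermediate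
9 | (S)-1-(7-methoxy-2,2-dimethyl-2H-chromen-6-yl)ethanol | COc1cc2c(cc1[C@H](C)O)C=CC(C)(C)O2 | intermediate
10 | 2-bromo-5-methylphenol | Cc1ccc(Br)c(O)c1 | starting material
11 | (2-bromo-5-methylphenoxy)triisopropylsilane | Cc1ccc(Br)c(O[Si](C(C)C)(C(C)C)C(C)C)c1 | intermediate
12 | prop-2-yn-1-ol | C#CCO | starting material
13 | [4-methyl-2-(triisopropylsilyloxy)phenyl]magnesium bromide | Cc1ccc([Mg]Br)c(O[Si](C(C)C)(C(C)C)C(C)C)c1 | intermediate
14 | 4-[4-methyl-2-(triisopropylsilyloxy)phenyl]-2,5-dihydro-1,2-oxamagnesole | Cc1ccc(C2=C[Mg]OC2)c(O[Si](C(C)C)(C(C)C)C(C)C)c1 | intermediate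
15 | (Z)-3-iodo-2-[4-methyl-2-(triisopropylsilyloxy)phenyl]prop-2-en-1-ol | I/C=C(\CO)c1ccc(C)cc1O[Si](C(C)C)(C(C)C)C(C)C | intermediate
16 | (Z)-tert-butyl{3-iodo-2-[4-methyl-2-(triisopropylsilyloxy)phenyl]prop-2-enyloxy}dimethylsilane | I/C=C(\CO[Si](C)(C)C(C)(C)C)c1ccc(C)cc1O[Si](C(C)C)(C(C)C)C(C)C | intermediate
17 | (S,Z)-bis-silyl ether of the target (primary O-SiMe2tBu, phenolic O-SiiPr3) | COc1cc2c(cc1[C@H](C)O/C=C(\CO[Si](C)(C)C(C)(C)C)c1ccc(C)cc1O[Si](C(C)C)(C(C)C)C(C)C)C=CC(C)(C)O2 | intermediate
18 | 2-[(Z)-3-hydroxy-1-{(1S)-1-(7-methoxy-2,2-dimethyl-2H-chromen-6-yl)ethoxy}prop-1-en-2-yl]-5-methylphenol | COc1cc2c(cc1[C@H](C)O/C=C(\CO)c1ccc(C)cc1O)C=CC(C)(C)O2 | target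

**Total step count:** 10.
**Longest linear sequence:** 7 steps (1, 2, 3, 4, 5, 9, 10) from 1. The ring B branch (steps 6–8) is convergent.

**Steps most likely to fail**

**Step 4.** C–O reductive elimination may be too slow. That would leave room for Z-to-E isomerisation of the alkene, β-carbon cleavage of the palladium alkoxide with loss of acetone, hydrodebromination, or intermolecular α-arylation. The fallback sets out from 6 and comes back at 7. It inverts the closure: oxygen is first placed on C8a and the pyran is then closed at O1–C2.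
- Miyaura borylation of 6 (PdCl2(dppf), bis(pinacolato)diboron, KOAc, dioxane, 80 °C) should give (Z)-1-[5-(3-hydroxy-3-methylbut-1-enyl)-2-methoxy-4-(4,4,5,5-tetramethyl-1,3,2-dioxaborolan-2-yl)phenyl]ethanone F1.
- Mild oxidation (NaBO3·4H2O, THF/H2O, 25 °C) should give (Z)-1-[4-hydroxy-5-(3-hydroxy-3-methylbut-1-enyl)-2-methoxyphenyl]ethanone F2.
- Catalytic pyridinium p-toluenesulfonate in warm toluene should dehydrate this diol through the allyl cation and o-quinone methide manifold to 7. This is the cyclisation known for the diols obtained from coumarins and methyl Grignard reagents.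

**Step 9.** Transfer of the hindered secondary benzylic alkoxide to copper may be sluggish at 80 °C. That would allow protodeiodination, redox erosion of the stereocentre, or silyl transfer from the phenol. The fallback sets out from 16 and comes back at 17. It replaces the halide coupling by an oxidative coupling at room temperature.
- Borylation of the alkenyl iodide with retention (PdCl2(PPh3)2, PPh3, KOPh, bis(pinacolato)diboron, toluene, 50 °C) should give (Z)-tert-butyldimethyl{2-[4-methyl-2-(triisopropylsilyloxy)phenyl]-3-(4,4,5,5-tetramethyl-1,3,2-dioxaborolan-2-yl)prop-2-enyloxy}silane F3.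
- This boronate, used in excess, should couple with 9 in a Chan–Lam-type vinyl etherification (Cu(OAc)2, Et3N, 4 Å molecular sieves, CH2Cl2, air, 25 °C) to give 17.

**Step 7.** The ortho-silyloxy Grignard reagent may add slowly or unselectively to the alkoxide. Prolonged warming could also trigger O-to-C silyl migration in the reagent. The fallback sets out from 11 and comes back at 15. It builds the same C–C bond by palladium-catalysed syn addition.
- An aromatic Finkelstein exchange (CuI, NaI, trans-N,N'-dimethylcyclohexane-1,2-diamine, dioxane, 110 °C) should give (2-iodo-5-methylphenoxy)triisopropylsilane F4.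
- Reductive Heck-type hydroarylation of commercial 3-(trimethylsilyl)prop-2-yn-1-ol (Pd(OAc)2, PPh3, HCO2H/Et3N, DMF, 50 °C) delivers aryl to the carbon remote from silicon and hydrogen syn to it. It should give (Z)-2-[4-methyl-2-(triisopropylsilyloxy)phenyl]-3-(trimethylsilyl)prop-2-en-1-ol F5.
- Iododesilylation with retention (NIS, MeCN, 0 °C) should then give 15.

**Further compounds**
F1 | step 4 | (Z)-1-[5-(3-hydroxy-3-methylbut-1-enyl)-2-methoxy-4-(4,4,5,5-tetramethyl-1,3,2-dioxaborolan-2-yl)phenyl]ethanone | COc1cc(B2OC(C)(C)C(C)(C)O2)c(/C=C\C(C)(C)O)cc1C(C)=O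
F2 | step 4 | (Z)-1-[4-hydroxy-5-(3-hydroxy-3-methylbut-1-enyl)-2-methoxyphenyl]ethanone | COc1cc(O)c(/C=C\C(C)(C)O)cc1C(C)=O
F3 | step 9 | (Z)-tert-butyldimethyl{2-[4-methyl-2-(triisopropylsilyloxy)phenyl]-3-(4,4,5,5-tetramethyl-1,3,2-dioxaborolan-2-yl)prop-2-enyloxy}silane | CC1(C)OB(/C=C(\CO[Si](C)(C)C(C)(C)C)c2ccc(C)cc2O[Si](C(C)C)(C(C)C)C(C)C)OC1(C)C
F4 | step 7 | (2-iodo-5-methylphenoxy)triisopropylsilane | Cc1ccc(I)c(O[Si](C(C)C)(C(C)C)C(C)C)c1
F5 | step 7 | (Z)-2-[4-methyl-2-(triisopropylsilyloxy)phenyl]-3-(trimethylsilyl)prop-2-en-1-ol | C[Si](C)(C)/C=C(\CO)c1ccc(C)cc1O[Si](C(C)C)(C(C)C)C(C)C
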